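The target is cut at its linking ester into a hydroxymethyl-acrylic acid carrying cyclohexene ring A and the tert-butyl ester of heptelidic acid (rings B and C). The two are joined at the end by carboxylate opening of the spiro-epoxide. The route rests on cutting ring A between sp2 carbon C3′, which carries CH2OH, and the bare methylene C4′. The key step exploits that C2′=C3′ is a masked acrylate flanked by the unfunctionalised C4′–C5′ bridge. In one pot, hydroboration and intramolecular B-alkyl Suzuki–Miyaura coupling close ring A with alkene position and geometry fixed. The precursor is an acyclic (Z)-α-iodoenoate with a vinyl group on C6′; its C1′/C6′ stereodiad comes from one organocatalytic Michael addition.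

Key step: step 7

Remark on the chemistry: atom labels follow the same pattern in both halves.
- Ring A (left cyclohexene): C1′ (acrylate arm), C2′H=C3′(C7′H2OH), C4′H2, C5′H2, C6′ (isopropyl).
- Ring B (right cyclohexane): C1–C6 likewise, with C7 = CH2O on C3.
- Ring C: the seven-membered lactone.
- Compound 27 and both enantiomers of the diphenylprolinol ether catalysts are assumed to be purchasable.

Step 1
Reactants: 1 2,2-dimethoxyacetaldehyde; 2 nitromethane
Product: 3 1,1-dimethoxy-3-nitropropan-2-ol (racemic)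
Conditions: K2CO3 (10 mol %), MeNO2/H2O, 0 °C → rt
Reagents that add atoms: none
Why: Base-catalysed Henry (nitroaldol) addition to a non-enolisable aldehyde; the carbinol centre is erased in step 2, so its configuration does not matter.

Step 2
Reactants: 3 1,1-dimethoxy-3-nitropropan-2-ol
Product: 4 (E)-3,3-dimethoxy-1-nitroprop-1-ene
Conditions: (CF3CO)2O, Et3N, CH2Cl2, −10 °C
Reagents that add atoms: none
Why: O-acylation of the β-nitro alcohol followed by E1cB elimination should give the thermodynamically preferred E-nitroalkene.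

Step 3
Reactants: 4 (E)-3,3-dimethoxy-1-nitroprop-1-ene; 5 3-methylbutanal
Product: 6 (2R,3R)-3-(dimethoxymethyl)-4-nitro-2-(propan-2-yl)butanal
Conditions: (S)-α,α-diphenylprolinol trimethylsilyl ether (10 mol %), 4-nitrophenol (10 mol %), toluene, 0 °C → rt
Reagents that add atoms: none
Why: Enamine-catalysed asymmetric Michael addition of an aldehyde to a nitroalkene: the E-enamine of 5, shielded on one face by the diphenyl(silyloxy)methyl group, adds through the synclinal transition state and should set C6′ and C1′ together as the syn diad, which is trans in ring A.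

Step 4
Reactants: 6 (2R,3R)-3-(dimethoxymethyl)-4-nitro-2-(propan-2-yl)butanal
Product: 7 (3S,4R)-4-(dimethoxymethyl)-5-nitro-3-(propan-2-yl)pent-1-ene
Conditions: Ph3PCH3Br (2.5 equiv), KOtBu (2.4 equiv), THF, −78 → 0 °C; AcOH quench
Reagents that add atoms: methyltriphenylphosphonium bromide, C[P+](c1ccccc1)(c1ccccc1)c1ccccc1.[Br-]
Why: Wittig methylenation; the excess ylide parks the acidic CH2NO2 group as its inert nitronate, and the fast, cold reaction should leave C6′ unepimerised.

Step 5
Reactants: 7 (3S,4R)-4-(dimethoxymethyl)-5-nitro-3-(propan-2-yl)pent-1-ene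
Product: 9 (2R,3S)-2-(dimethoxymethyl)-3-(propan-2-yl)pent-4-enal, via sodium nitronate 8 (not isolated)
Conditions: NaOMe, MeOH, 0 °C; then aq. TiCl3/NH4OAc (pH 6), 0 °C → rt; crude product used at once
Reagents that add atoms: water, O
Why: Reductive Nef reaction: TiCl3 reduces the nitronate to the imine, which hydrolyses at pH 6, where the terminal alkene and the dimethyl acetal should survive and C1′ should not enolise.

Step 6
Reactants: 9 (2R,3S)-2-(dimethoxymethyl)-3-(propan-2-yl)pent-4-enal
Product: 10 ethyl (2Z,4R,5S)-4-(dimethoxymethyl)-2-iodo-5-(propan-2-yl)hepta-2,6-dienoate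
Conditions: Ph3P=CHCO2Et, NIS, CH2Cl2, −20 °C; then 9, −20 °C → rt
Reagents that add atoms: ethyl (triphenylphosphoranylidene)acetate, CCOC(=O)C=P(c1ccccc1)(c1ccccc1)c1ccccc1; N-iodosuccinimide, O=C1CCC(=O)N1I
Why: Wittig olefination with the α-iodo stabilised ylide made in situ places the ester trans to the alkyl residue, so the Z-iodide (I cis to C1′) should predominate under neutral conditions that spare the labile aldehyde.

Step 7
Reactants: 10 ethyl (2Z,4R,5S)-4-(dimethoxymethyl)-2-iodo-5-(propan-2-yl)hepta-2,6-dienoate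
Product: 12 ethyl (3R,4R)-3-(dimethoxymethyl)-4-(propan-2-yl)cyclohex-1-ene-1-carboxylate, via B-alkyl-9-BBN adduct 11 (not isolated)
Conditions: 9-BBN-H (1.3 equiv), THF, 0 °C → rt; then slow addition to Pd(dppf)Cl2 (10 mol %), AsPh3 (10 mol %), Cs2CO3 (3 equiv), DMF/THF/H2O, 50 °C, final 5 mM
Reagents that add atoms: none
Why: 9-BBN-H adds anti-Markovnikov to the only monosubstituted alkene (C4′=C5′) to give borane 11; zerovalent palladium then inserts into the C3′–I bond, the base-activated B-alkyl group transmetalates within the same molecule, and reductive elimination from a seven-membered palladacycle forges C3′–C4′. The closest known reaction types are the intramolecular B-alkyl Suzuki–Miyaura coupling of ω-boryl alkenyl halides and the B-alkyl coupling of α-iodo-α,β-unsaturated carbonyl compounds with Pd(dppf)Cl2/AsPh3/Cs2CO3. Ring A closes as a six-membered carbocycle with the alkene endocyclic, which is possible only from the Z-iodide because I and C1′ are cis. No stereocentre is created: C1′ and C6′ are untouched and end up trans-diequatorial, and the stereoretentive coupling fixes the alkene between C2′ and C3′, so no regioisomeric cyclohexene can form. The step needs chemoselective hydroboration, secured by the steric and electronic gap between the vinyl group and the electron-poor trisubstituted iodoacrylate (ester and acetal are inert). It also needs cyclisation to win over oligomerisation and β-hydride elimination, secured by slow addition at high dilution and the wide-bite-angle dppf ligand.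

Step 8
Reactants: 12 ethyl (3R,4R)-3-(dimethoxymethyl)-4-(propan-2-yl)cyclohex-1-ene-1-carboxylate
Product: 13 [(3R,4R)-3-(dimethoxymethyl)-4-(propan-2-yl)cyclohex-1-en-1-yl]methanol
Conditions: DIBAL-H (2.5 equiv), CH2Cl2, −78 °C; aq. Rochelle salt
Reagents that add atoms: none
Why: 1,2-Reduction of the α,β-unsaturated ester with DIBAL-H gives the allylic alcohol C7′H2OH and does not touch the acetal.

Step 9
Reactants: 13 [(3R,4R)-3-(dimethoxymethyl)-4-(propan-2-yl)cyclohex-1-en-1-yl]methanol
Product: 14 (1R,6R)-3-(hydroxymethyl)-6-(propan-2-yl)cyclohex-2-ene-1-carbaldehyde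
Conditions: 10 % aq. oxalic acid on silica gel, CH2Cl2, rt
Reagents that add atoms: water, O
Why: Mild heterogeneous acetal hydrolysis should release the aldehyde without moving the β,γ-double bond, and the trans arrangement at C1′ is also the thermodynamic one.

Step 10
Reactants: 14 (1R,6R)-3-(hydroxymethyl)-6-(propan-2-yl)cyclohex-2-ene-1-carbaldehyde
Product: 15 methyl (2Z)-3-[(1R,6R)-3-(hydroxymethyl)-6-(propan-2-yl)cyclohex-2-en-1-yl]-2-iodoprop-2-enoate
Conditions: Ph3P=CHCO2Me, NIS, CH2Cl2, −20 °C; then 14, −20 °C → rt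
Reagents that add atoms: methyl (triphenylphosphoranylidene)acetate, COC(=O)C=P(c1ccccc1)(c1ccccc1)c1ccccc1; N-iodosuccinimide, O=C1CCC(=O)N1I
Why: The same neutral iodo-Wittig olefination as in step 6 tolerates the free alcohol and should set the trisubstituted alkene with the ester trans and iodine cis to C1′.

Step 11
Reactants: 15 methyl (2Z)-3-[(1R,6R)-3-(hydroxymethyl)-6-(propan-2-yl)cyclohex-2-en-1-yl]-2-iodoprop-2-enoate
Product: 16 methyl (2E)-2-(hydroxymethyl)-3-[(1R,6R)-3-(hydroxymethyl)-6-(propan-2-yl)cyclohex-2-en-1-yl]prop-2-enoate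
Conditions: Bu3SnCH2OH, Pd2(dba)3 (2.5 mol %), AsPh3 (20 mol %), CuI (10 mol %), NMP, 45 °C
Reagents that add atoms: (tributylstannyl)methanol, CCCC[Sn](CO)(CCCC)CCCC
Why: Stille coupling replaces iodine by CH2OH with retention, which turns the Z-iodide into the required E-2-(hydroxymethyl)enoate with CH2OH cis to C1′.

Step 12
Reactants: 16 methyl (2E)-2-(hydroxymethyl)-3-[(1R,6R)-3-(hydroxymethyl)-6-(propan-2-yl)cyclohex-2-en-1-yl]prop-2-enoate
Product: 17 (2E)-2-(hydroxymethyl)-3-[(1R,6R)-3-(hydroxymethyl)-6-(propan-2-yl)cyclohex-2-en-1-yl]prop-2-enoic acid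
Conditions: LiOH (3 equiv), THF/MeOH/H2O, rt; 1 M HCl to pH 3
Reagents that add atoms: lithium hydroxide, [Li+].[OH-]
Why: Simple saponification of the methyl ester; no other hydrolysable group is present.

Step 13
Reactants: 5 3-methylbutanal; 18 but-3-en-2-one
Product: 19 (2R)-5-oxo-2-(propan-2-yl)hexanal
Conditions: (R)-2-[methoxy(diphenyl)methyl]pyrrolidine (5 mol %), ethyl 3,4-dihydroxybenzoate (20 mol %), neat, 4 °C
Reagents that add atoms: none
Why: Enamine-catalysed asymmetric Michael addition of an aldehyde to a vinyl ketone; the R-configured catalyst leaves open the enamine face that should give C6 of ring B in the R configuration.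

Step 14
Reactants: 19 (2R)-5-oxo-2-(propan-2-yl)hexanal
Product: 20 (4R)-4-(propan-2-yl)cyclohex-2-en-1-one
Conditions: LiOH (0.3 equiv), i-PrOH, rt
Reagents that add atoms: none
Why: Intramolecular aldol condensation of the methyl ketone onto the aldehyde gives the cyclohexenone, and the mild catalytic base limits γ-deprotonation and hence racemisation.

Step 15
Reactants: 20 (4R)-4-(propan-2-yl)cyclohex-2-en-1-one
Product: 22 (2R,3R,4R)-3-ethenyl-2-(hydroxymethyl)-4-(propan-2-yl)cyclohexan-1-one, via bromomagnesium enolate 21 (not isolated)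
Conditions: CH2=CHMgBr, CuBr·SMe2 (15 mol %), THF/Me2S, −78 °C; then monomeric HCHO in THF, −78 °C; aq. NH4Cl
Reagents that add atoms: vinylmagnesium bromide, C=C[Mg]Br; formaldehyde, C=O
Why: Copper-catalysed conjugate addition anti to the C6 isopropyl group, then aldol trapping of the regiodefined enolate anti to the new vinyl group, should set C1 and C2 by substrate control as the all-equatorial ketone.

Step 16
Reactants: 22 (2R,3R,4R)-3-ethenyl-2-(hydroxymethyl)-4-(propan-2-yl)cyclohexan-1-one
Product: 23 (2R,3R,4R)-2-{[(tert-butyldimethylsilyl)oxy]methyl}-3-ethenyl-4-(propan-2-yl)cyclohexan-1-one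
Conditions: TBSCl, imidazole, CH2Cl2, 0 °C
Reagents that add atoms: tert-butyldimethylsilyl chloride, CC(C)(C)[Si](C)(C)Cl
Why: Silylation of the primary alcohol blocks retro-aldol and dehydration of the β-hydroxy ketone before the basic ylide step.

Step 17
Reactants: 23 (2R,3R,4R)-2-{[(tert-butyldimethylsilyl)oxy]methyl}-3-ethenyl-4-(propan-2-yl)cyclohexan-1-one
Product: 24 tert-butyl{[(3S,4R,5R,6R)-5-ethenyl-6-(propan-2-yl)-1-oxaspiro[2.5]octan-4-yl]methoxy}dimethylsilane
Conditions: Me3SI, NaH, DMSO/THF, 0 °C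
Reagents that add atoms: trimethylsulfonium iodide, C[S+](C)C.[I-]
Why: Corey–Chaykovsky epoxidation: the small unstabilised sulfonium ylide adds irreversibly along the axial trajectory of the chair ketone, so C7 should become axial and the oxygen equatorial, which is the C3 configuration of the target.

Step 18
Reactants: 24 tert-butyl{[(3S,4R,5R,6R)-5-ethenyl-6-(propan-2-yl)-1-oxaspiro[2.5]octan-4-yl]methoxy}dimethylsilane
Product: 25 [(3S,4R,5R,6R)-5-ethenyl-6-(propan-2-yl)-1-oxaspiro[2.5]octan-4-yl]methanol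
Conditions: Bu4NF, THF, 0 °C
Reagents that add atoms: none
Why: Fluoride desilylation; the alkoxide cannot reach the backside of the C7–O bond, so the epoxide should survive.

Step 19
Reactants: 25 [(3S,4R,5R,6R)-5-ethenyl-6-(propan-2-yl)-1-oxaspiro[2.5]octan-4-yl]methanol
Product: 26 (3S,4S,5R,6R)-5-ethenyl-6-(propan-2-yl)-1-oxaspiro[2.5]octane-4-carboxylic acid
Conditions: TEMPO (10 mol %), NaClO2 (2 equiv), NaOCl (2 mol %), MeCN/phosphate buffer pH 6.7, 35 °C
Reagents that add atoms: sodium chlorite, [Na+].[O-]Cl=O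
Why: TEMPO/chlorite oxidation of the primary alcohol to the acid at buffered pH spares the vinyl group and the acid-labile epoxide and keeps C2 in its equatorial, thermodynamic configuration.

Step 20
Reactants: 26 (3S,4S,5R,6R)-5-ethenyl-6-(propan-2-yl)-1-oxaspiro[2.5]octane-4-carboxylic acid; 27 tert-butyl 2-(bromomethyl)prop-2-enoate
Product: 28 2-(tert-butoxycarbonyl)prop-2-en-1-yl (3S,4S,5R,6R)-5-ethenyl-6-(propan-2-yl)-1-oxaspiro[2.5]octane-4-carboxylate
Conditions: K2CO3, DMF, 0 °C → rt
Reagents that add atoms: none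
Why: O-alkylation of the carboxylate with a reactive allylic bromide (SN2 and SN2′ give the same ester) avoids activating the hindered acid next to the epoxide.

Step 21
Reactants: 28 2-(tert-butoxycarbonyl)prop-2-en-1-yl (3S,4S,5R,6R)-5-ethenyl-6-(propan-2-yl)-1-oxaspiro[2.5]octane-4-carboxylate
Product: 29 heptelidic acid tert-butyl ester (trans-fused rings B and C, spiro-epoxide at C3 with axial CH2, isopropyl at C6)
Conditions: second-generation Hoveyda–Grubbs catalyst (10 mol %), toluene (2 mM), 80 °C, argon sparge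
Reagents that add atoms: none
Why: Ring-closing metathesis between the C1 vinyl group and the 1,1-disubstituted acrylate closes the seven-membered lactone ring C, whose size enforces the alkene geometry with CH2O cis to C1.

Step 22
Reactants: 29 heptelidic acid tert-butyl ester; 17 (2E)-2-(hydroxymethyl)-3-[(1R,6R)-3-(hydroxymethyl)-6-(propan-2-yl)cyclohex-2-en-1-yl]prop-2-enoic acid
Product: 30 tert-butyl ester of the target
Conditions: 17 (1.3 equiv), Cs2CO3 (0.2 equiv), DMF, 60 °C
Reagents that add atoms: none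
Why: Carboxylate SN2 opening of the 2,2-disubstituted epoxide at its CH2 terminus C7 leaves the C3–O bond and configuration untouched; the neutral alcohols of 17 are far poorer nucleophiles, and the free acid re-protonates the tertiary alkoxide so that only a weakly basic carboxylate is present.

Step 23
Reactants: 30 tert-butyl ester of the target
Product: 32 CNP0361406.2 (target), via tetrakis(trimethylsilyl) derivative 31 (not isolated)
Conditions: TMSOTf (10 equiv), 2,6-lutidine (15 equiv), CH2Cl2, 0 °C → rt; then aq. citric acid, THF, rt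
Reagents that add atoms: none
Why: Silyl triflate-mediated cleavage of the tert-butyl ester (loss of isobutene from the O-silylated ester) under lutidine buffering avoids protic acid that could ionise the allylic alcohols, and the transient trimethylsilyl groups of 31 should fall off in the mildly acidic work-up.

Compound list
1 | 2,2-dimethoxyacetaldehyde | COC(OC)C=O | starting material
2 | nitromethane | C[N+](=O)[O-] | starting material
3 | 1,1-dimethoxy-3-nitropropan-2-ol (racemic) | COC(OC)C(O)C[N+](=O)[O-] | intermediate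
4 | (E)-3,3-dimethoxy-1-nitroprop-1-ene | COC(OC)/C=C/[N+](=O)[O-] | intermediate
5 | 3-methylbutanal (isovaleraldehyde) | CC(C)CC=O | starting material
6 | (2R,3R)-3-(dimethoxymethyl)-4-nitro-2-(propan-2-yl)butanal | COC(OC)[C@@H](C[N+](=O)[O-])[C@H](C=O)C(C)C | intermediate
7 | (3S,4R)-4-(dimethoxymethyl)-5-nitro-3-(propan-2-yl)pent-1-ene | COC(OC)[C@@H](C[N+](=O)[O-])[C@H](C=C)C(C)C | intermediate
8 | sodium nitronate of 7 | COC(OC)[C@@H](C=[N+]([O-])[O-])[C@H](C=C)C(C)C.[Na+] | intermediate
9 | (2R,3S)-2-(dimethoxymethyl)-3-(propan-2-yl)pent-4-enal | COC(OC)[C@@H](C=O)[C@H](C=C)C(C)C | intermediate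
10 | ethyl (2Z,4R,5S)-4-(dimethoxymethyl)-2-iodo-5-(propan-2-yl)hepta-2,6-dienoate | COC(OC)[C@@H](/C=C(\I)C(=O)OCC)[C@H](C=C)C(C)C | intermediate
11 | ethyl (2Z,4R,5R)-7-(9-borabicyclo[3.3.1]nonan-9-yl)-4-(dimethoxymethyl)-2-iodo-5-(propan-2-yl)hept-2-enoate | COC(OC)[C@@H](/C=C(\I)C(=O)OCC)[C@H](CCB1C2CCCC1CCC2)C(C)C | intermediate
12 | ethyl (3R,4R)-3-(dimethoxymethyl)-4-(propan-2-yl)cyclohex-1-ene-1-carboxylate | COC(OC)[C@H]1C=C(C(=O)OCC)CC[C@@H]1C(C)C | intermediate
13 | [(3R,4R)-3-(dimethoxymethyl)-4-(propan-2-yl)cyclohex-1-en-1-yl]methanol | COC(OC)[C@H]1C=C(CO)CC[C@@H]1C(C)C | intermediate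
14 | (1R,6R)-3-(hydroxymethyl)-6-(propan-2-yl)cyclohex-2-ene-1-carbaldehyde | O=C[C@H]1C=C(CO)CC[C@@H]1C(C)C | intermediate
15 | methyl (2Z)-3-[(1R,6R)-3-(hydroxymethyl)-6-(propan-2-yl)cyclohex-2-en-1-yl]-2-iodoprop-2-enoate | COC(=O)/C(I)=C/[C@H]1C=C(CO)CC[C@@H]1C(C)C | intermediate
16 | methyl (2E)-2-(hydroxymethyl)-3-[(1R,6R)-3-(hydroxymethyl)-6-(propan-2-yl)cyclohex-2-en-1-yl]prop-2-enoate | COC(=O)/C(CO)=C/[C@H]1C=C(CO)CC[C@@H]1C(C)C | intermediate
17 | (2E)-2-(hydroxymethyl)-3-[(1R,6R)-3-(hydroxymethyl)-6-(propan-2-yl)cyclohex-2-en-1-yl]prop-2-enoic acid | OC(=O)/C(CO)=C/[C@H]1C=C(CO)CC[C@@H]1C(C)C | intermediate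
18 | but-3-en-2-one (methyl vinyl ketone) | CC(=O)C=C | starting material
19 | (2R)-5-oxo-2-(propan-2-yl)hexanal | CC(C)[C@H](C=O)CCC(C)=O | intermediate
20 | (4R)-4-(propan-2-yl)cyclohex-2-en-1-one | CC(C)[C@H]1CCC(=O)C=C1 | intermediate
21 | bromomagnesium enolate of trans-3-ethenyl-4-(propan-2-yl)cyclohexanone (C2=C3 enolate) | CC(C)[C@H]1CCC(O[Mg]Br)=C[C@@H]1C=C | intermediate
22 | (2R,3R,4R)-3-ethenyl-2-(hydroxymethyl)-4-(propan-2-yl)cyclohexan-1-one | CC(C)[C@H]1CCC(=O)[C@@H](CO)[C@@H]1C=C | intermediate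
23 | (2R,3R,4R)-2-{[(tert-butyldimethylsilyl)oxy]methyl}-3-ethenyl-4-(propan-2-yl)cyclohexan-1-one | CC(C)[C@H]1CCC(=O)[C@@H](CO[Si](C)(C)C(C)(C)C)[C@@H]1C=C | intermediate
24 | tert-butyl{[(3S,4R,5R,6R)-5-ethenyl-6-(propan-2-yl)-1-oxaspiro[2.5]octan-4-yl]methoxy}dimethylsilane | CC(C)[C@H]1CC[C@@]2(CO2)[C@@H](CO[Si](C)(C)C(C)(C)C)[C@@H]1C=C | intermediate
25 | [(3S,4R,5R,6R)-5-ethenyl-6-(propan-2-yl)-1-oxaspiro[2.5]octan-4-yl]methanol | CC(C)[C@H]1CC[C@@]2(CO2)[C@@H](CO)[C@@H]1C=C | intermediate
26 | (3S,4S,5R,6R)-5-ethenyl-6-(propan-2-yl)-1-oxaspiro[2.5]octane-4-carboxylic acid | CC(C)[C@H]1CC[C@@]2(CO2)[C@@H](C(=O)O)[C@@H]1C=C | intermediate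
27 | tert-butyl 2-(bromomethyl)prop-2-enoate | C=C(CBr)C(=O)OC(C)(C)C | starting material
28 | 2-(tert-butoxycarbonyl)prop-2-en-1-yl (3S,4S,5R,6R)-5-ethenyl-6-(propan-2-yl)-1-oxaspiro[2.5]octane-4-carboxylate | CC(C)[C@H]1CC[C@@]2(CO2)[C@@H](C(=O)OCC(=C)C(=O)OC(C)(C)C)[C@@H]1C=C | intermediate
29 | heptelidic acid tert-butyl ester (trans-fused cyclohexane/unsaturated seven-membered lactone, spiro-epoxide with axial CH2) | CC(C)[C@H]1CC[C@@]2(CO2)[C@H]3C(=O)OCC(C(=O)OC(C)(C)C)=C[C@H]13 | intermediate
30 | tert-butyl ester of the target | CC(C)[C@H]1CC[C@@](O)(COC(=O)/C(=C/[C@H]2C=C(CO)CC[C@@H]2C(C)C)CO)[C@H]2C(=O)OCC(C(=O)OC(C)(C)C)=C[C@H]12 | intermediate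
31 | tris(O-trimethylsilyl) ether trimethylsilyl ester of the target | CC(C)[C@H]1CC[C@@](O[Si](C)(C)C)(COC(=O)/C(=C/[C@H]2C=C(CO[Si](C)(C)C)CC[C@@H]2C(C)C)CO[Si](C)(C)C)[C@H]2C(=O)OCC(C(=O)O[Si](C)(C)C)=C[C@H]12 | intermediate
32 | CNP0361406.2 | CC(C)[C@H]1CC[C@@](O)(COC(=O)/C(=C/[C@H]2C=C(CO)CC[C@@H]2C(C)C)CO)[C@H]2C(=O)OCC(C(=O)O)=C[C@H]12 | target

Total step count: 23. Longest linear sequence: 14 steps (steps 1–12, 22, 23).

Steps most likely to fail

**Step 5.** During the aqueous Nef reaction and handling of the aldehyde, the acetal may hydrolyse, methanol may be lost by β-elimination, or C1′ may epimerise.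
- The fallback never exposes the free aldehyde to water or to isolation. It sets out from 7 and comes back at 10.
- The nitro group is converted directly to the acid with NaNO2/AcOH in DMSO at 35 °C, giving (2S,3S)-2-(dimethoxymethyl)-3-(propan-2-yl)pent-4-enoic acid F1.
- LiAlH4 in Et2O reduces it to (2R,3S)-2-(dimethoxymethyl)-3-(propan-2-yl)pent-4-en-1-ol F2.
- F2 is oxidised with Dess–Martin periodinane/NaHCO3 in CH2Cl2 in the presence of the preformed ylide Ph3P=C(I)CO2Et, so the aldehyde is trapped as it forms.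

**Step 7.** Protodeboronation, β-hydride elimination at the alkylpalladium stage, intermolecular coupling, or erosion of the alkenylpalladium geometry may outrun ring closure.
- The fallback makes the C3′–C4′ bond by an anionic Michael-initiated ring closure instead of a cross-coupling. It sets out from 9 and comes back at 12.
- Wittig reaction with Ph3P=CHCO2Et gives ethyl (2E,4S,5S)-4-(dimethoxymethyl)-5-(propan-2-yl)hepta-2,6-dienoate F3.
- 9-BBN-H then NaBO3 gives ethyl (2E,4S,5R)-4-(dimethoxymethyl)-7-hydroxy-5-(propan-2-yl)hept-2-enoate F4.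
- I2/PPh3/imidazole gives ethyl (2E,4S,5R)-4-(dimethoxymethyl)-7-iodo-5-(propan-2-yl)hept-2-enoate F5.
- PBu3 in t-BuOH adds to C2′, and the resulting enolate alkylates C4′ (intramolecular Morita–Baylis–Hillman-type alkylation). This gives [(5R,6S)-6-(dimethoxymethyl)-2-(ethoxycarbonyl)-5-(propan-2-yl)cyclohexyl]tributylphosphonium iodide F6.
- KOH with BnEt3NCl then expels PBu3 from F6.

**Step 21.** The ruthenium carbene may fail to engage the hindered C1 vinyl group or the electron-poor 1,1-disubstituted alkene, so that dimerisation by cross-metathesis takes over.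
- The fallback closes ring C by a carbonyl olefination. It sets out from 26 and comes back at 29.
- Ozonolysis (O3, CH2Cl2/MeOH, −78 °C; Me2S) gives (3S,4S,5R,6R)-5-formyl-6-(propan-2-yl)-1-oxaspiro[2.5]octane-4-carboxylic acid F7.
- With Cs2CO3 and tert-butyl 2-(diethoxyphosphoryl)prop-2-enoate in THF, the carboxylate adds in oxa-Michael fashion. This gives 3-tert-butoxy-2-(diethoxyphosphoryl)-3-oxopropyl (3S,4S,5R,6R)-5-formyl-6-(propan-2-yl)-1-oxaspiro[2.5]octane-4-carboxylate F8.
- The phosphonate anion of F8 closes the lactone by intramolecular Horner–Wadsworth–Emmons reaction.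

Further compounds
F1 | step 5 | (2S,3S)-2-(dimethoxymethyl)-3-(propan-2-yl)pent-4-enoic acid | COC(OC)[C@@H](C(=O)O)[C@H](C=C)C(C)C
F2 | step 5 | (2R,3S)-2-(dimethoxymethyl)-3-(propan-2-yl)pent-4-en-1-ol | COC(OC)[C@@H](CO)[C@H](C=C)C(C)C
F3 | step 7 | ethyl (2E,4S,5S)-4-(dimethoxymethyl)-5-(propan-2-yl)hepta-2,6-dienoate | COC(OC)[C@@H](/C=C/C(=O)OCC)[C@H](C=C)C(C)C
F4 | step 7 | ethyl (2E,4S,5R)-4-(dimethoxymethyl)-7-hydroxy-5-(propan-2-yl)hept-2-enoate | COC(OC)[C@@H](/C=C/C(=O)OCC)[C@H](CCO)C(C)C
F5 | step 7 | ethyl (2E,4S,5R)-4-(dimethoxymethyl)-7-iodo-5-(propan-2-yl)hept-2-enoate | COC(OC)[C@@H](/C=C/C(=O)OCC)[C@H](CCI)C(C)C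
F6 | step 7 | [(5R,6S)-6-(dimethoxymethyl)-2-(ethoxycarbonyl)-5-(propan-2-yl)cyclohexyl]tributylphosphonium iodide | COC(OC)[C@H]1C([P+](CCCC)(CCCC)CCCC)C(C(=O)OCC)CC[C@@H]1C(C)C.[I-]
F7 | step 21 | (3S,4S,5R,6R)-5-formyl-6-(propan-2-yl)-1-oxaspiro[2.5]octane-4-carboxylic acid | CC(C)[C@H]1CC[C@@]2(CO2)[C@@H](C(=O)O)[C@@H]1C=O
F8 | step 21 | 3-tert-butoxy-2-(diethoxyphosphoryl)-3-oxopropyl (3S,4S,5R,6R)-5-formyl-6-(propan-2-yl)-1-oxaspiro[2.5]octane-4-carboxylate | CC(C)[C@H]1CC[C@@]2(CO2)[C@@H](C(=O)OCC(P(=O)(OCC)OCC)C(=O)OC(C)(C)C)[C@@H]1C=O
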